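## Retrosynthetic overview
- The C3=C4 alkene is made last, by E1 dehydration and MOM removal from a 4‑hydroxy‑1‑aryl‑2,3‑dimethyltetralin.
- The C1–H bond comes from invertive ionic hydrogenolysis of the C1–O bond of a 1‑aryl‑1,4‑epoxytetralin. This places the aryl group cis to the C2 methyl.
- The second methyl group is the reduced CHO group of an oxa‑bridged Diels–Alder adduct of crotonaldehyde, which supplies C2, C3 and both methyl carbons.
- Key step: a hydroxy‑aldehyde closes to an isobenzofuran and is trapped by a chiral crotonaldehyde iminium ion. The furan ring and carbocycle B form together, and the absolute configuration at C2 is set here. The O‑bridge is opened later.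
- The hydroxy‑aldehyde comes from two molecules of MOM‑protected syringaldehyde, joined by directed ortho‑lithiation.

Assumption: the SMILES is read as the (1S,2S) isomer, with the aryl group and the C2 methyl cis. The carbon labels C1–C8a of the target's dihydronaphthalene are used for all intermediates.

## Route

Step 1
Reactants: 1 syringaldehyde (4‑hydroxy‑3,5‑dimethoxybenzaldehyde)
Product: 2 3,5‑dimethoxy‑4‑(methoxymethoxy)benzaldehyde
Conditions: MOMCl, iPr2NEt, CH2Cl2, 0 °C → rt
Reagents that add atoms: chloromethyl methyl ether, COCCl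
Why: Williamson‑type O‑alkylation (MOM acetal protection) masks the phenol against the organolithium chemistry that follows, and no stereocentre is involved.

Step 2
Reactants: 2 3,5‑dimethoxy‑4‑(methoxymethoxy)benzaldehyde (two molecules, one lithiated and one as the electrophile)
Product: 4 2‑{hydroxy[3,5‑dimethoxy‑4‑(methoxymethoxy)phenyl]methyl}‑3,5‑dimethoxy‑4‑(methoxymethoxy)benzaldehyde (racemic carbinol in equilibrium with its lactol), via ortho‑lithiated amino alkoxide 3 (not isolated)
Conditions: Me2NCH2CH2N(Me)Li (amine + n‑BuLi), THF, −20 °C; n‑BuLi, −20 → 0 °C; second portion of 2, −78 °C → rt; H2O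
Reagents that add atoms: none
Why: In this α‑amino‑alkoxide (Comins‑type) directed ortho‑lithiation the CHO is masked in situ and, together with the 3‑OMe group, directs lithium to C2 (the future C8a); the aryllithium then adds to a second aldehyde to form C8a–C1, and the new carbinol centre is racemic but is erased in step 3.

Step 3
Reactants: 4 the hydroxy‑aldehyde from step 2; 5 (E)‑crotonaldehyde
Product: 7 (1S,2R,3R,4S)‑1‑[3,5‑dimethoxy‑4‑(methoxymethoxy)phenyl]‑6,8‑dimethoxy‑7‑(methoxymethoxy)‑3‑methyl‑1,2,3,4‑tetrahydro‑1,4‑epoxynaphthalene‑2‑carbaldehyde (exo‑CHO/endo‑CH3 major isomer), via 1‑aryl‑isobenzofuran 6 (not isolated)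
Conditions: (5S)‑5‑benzyl‑2,2,3‑trimethylimidazolidin‑4‑one·HCl (20 mol %), MeCN–H2O 19:1, Ar, dark, 23 °C
Reagents that add atoms: none
Why: Proposed new method: the acidic catalyst salt dehydrates the lactol form of 4 (oxocarbenium ion, then loss of the C1–H proton) to the electron‑rich 1‑aryl‑isobenzofuran 6, which is trapped at once in an iminium‑catalysed (MacMillan‑type) Diels–Alder reaction by the LUMO‑lowered (E)‑iminium ion of 5, one face of which is shielded by the benzyl group, so the furan ring and the carbocycle of the oxa‑bridged bicycle form in one operation and C2 (and C3) are fixed by the π‑face of the enal alone; the nucleophilic unsubstituted furan carbon C4 should bond to the β‑carbon (placing CHO next to C1, exo), but the regio‑ and exo/endo‑isomers all carry the same C2 configuration and are expected to converge in steps 4–6; the closest known reaction types are the same imidazolidinone‑catalysed, exo‑selective cycloaddition of isolated 1,3‑diphenylisobenzofuran with crotonaldehyde, and the acid‑catalysed generation and in situ trapping of isobenzofurans from hydroxyphthalans.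

Step 4
Reactants: 7 the oxa‑bridged aldehyde from step 3
Product: 9 (1S,2R,3R,4S)‑1‑[3,5‑dimethoxy‑4‑(methoxymethoxy)phenyl]‑6,8‑dimethoxy‑7‑(methoxymethoxy)‑2,3‑dimethyl‑1,2,3,4‑tetrahydro‑1,4‑epoxynaphthalene, via tosylhydrazone 8 (not isolated)
Conditions: TsNHNH2, THF, rt; catecholborane, CHCl3, −10 °C; NaOAc·3H2O, 50 °C
Reagents that add atoms: none
Why: In this Caglioti‑type tosylhydrazone reduction (catecholborane variant) hydride adds to C=N, sulfinate leaves and the diazene loses N2 to give CH3; the near‑neutral conditions spare the acid‑labile bridge and leave C2 untouched.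

Step 5
Reactants: 9 the 2,3‑dimethyl‑1,4‑epoxytetralin from step 4
Product: 10 (1S,2R,3S,4S)‑4‑[3,5‑dimethoxy‑4‑(methoxymethoxy)phenyl]‑5,7‑dimethoxy‑6‑(methoxymethoxy)‑2,3‑dimethyl‑1,2,3,4‑tetrahydronaphthalen‑1‑ol (target numbering: 1S,2S,3R,4S with OH on C4)
Conditions: Et3SiH, CF3CO2H, CH2Cl2, −45 °C; NaHCO3 quench at −45 °C
Reagents that add atoms: none
Why: In this ionic hydrogenation (Kursanov–Parnes type) only the tertiary, doubly benzylic C1–O bond ionises at this temperature, and the silane delivers hydride to the face opposite both the departing oxygen and the pseudo‑axial C2 methyl, so C1–H forms with inversion and the aryl group ends cis to the C2 methyl (1S); the less stabilised C4 carbinol and the MOM groups survive the cold, short exposure.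

Step 6
Reactants: 10 the 4‑hydroxy‑tetralin from step 5
Product: 11 4‑[(1S,2S)‑7‑hydroxy‑6,8‑dimethoxy‑2,3‑dimethyl‑1,2‑dihydronaphthalen‑1‑yl]‑2,6‑dimethoxyphenol (target)
Conditions: 3 M aq HCl, THF, 45 °C
Reagents that add atoms: none
Why: Acid hydrolysis removes both MOM acetals, and E1 dehydration through the p‑hydroxybenzylic cation (quinone methide) at C4 with loss of H3 gives the conjugated trisubstituted styrene; this destroys the auxiliary centres C3 and C4 while C1 and C2 take no part.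

## Compound list
1 | syringaldehyde | COc1cc(C=O)cc(OC)c1O | starting material
2 | 3,5‑dimethoxy‑4‑(methoxymethoxy)benzaldehyde | COCOc1c(OC)cc(C=O)cc1OC | intermediate
3 | ortho‑lithiated lithium α‑amino alkoxide of 2 (not isolated) | [Li]c1c(OC)c(OCOC)c(OC)cc1C(O[Li])N(C)CCN(C)C | intermediate
4 | 2‑{hydroxy[3,5‑dimethoxy‑4‑(methoxymethoxy)phenyl]methyl}‑3,5‑dimethoxy‑4‑(methoxymethoxy)benzaldehyde (racemic carbinol, centre erased in step 3) | O=Cc1cc(OC)c(OCOC)c(OC)c1C(O)c1cc(OC)c(OCOC)c(OC)c1 | intermediate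
5 | (E)‑crotonaldehyde | C/C=C/C=O | starting material
6 | 1‑[3,5‑dimethoxy‑4‑(methoxymethoxy)phenyl]‑5,7‑dimethoxy‑6‑(methoxymethoxy)‑2‑benzofuran (not isolated) | COCOc1c(OC)cc(cc1OC)-c1occ2cc(OC)c(OCOC)c(OC)c12 | intermediate
7 | (1S,2R,3R,4S) oxa‑bridged aldehyde, exo‑CHO/endo‑CH3 | O=C[C@@H]1[C@@H](C)[C@@H]2O[C@@]1(c3cc(OC)c(OCOC)c(OC)c3)c4c(OC)c(OCOC)c(OC)cc24 | intermediate
8 | (E)‑tosylhydrazone of 7 (not isolated) | Cc1ccc(cc1)S(=O)(=O)N/N=C/[C@@H]1[C@@H](C)[C@@H]2O[C@@]1(c3cc(OC)c(OCOC)c(OC)c3)c4c(OC)c(OCOC)c(OC)cc24 | intermediate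
9 | (1S,2R,3R,4S)‑1‑aryl‑2,3‑dimethyl‑1,4‑epoxytetralin | C[C@@H]1[C@@H](C)[C@@H]2O[C@@]1(c3cc(OC)c(OCOC)c(OC)c3)c4c(OC)c(OCOC)c(OC)cc24 | intermediate
10 | (1S,2R,3S,4S)‑4‑aryl‑2,3‑dimethyltetralin‑1‑ol, bis‑MOM ether | COCOc1c(OC)cc([C@H]2c3c(OC)c(OCOC)c(OC)cc3[C@@H](O)[C@H](C)[C@H]2C)cc1OC | intermediate
11 | 4‑[(1S,2S)‑7‑hydroxy‑6,8‑dimethoxy‑2,3‑dimethyl‑1,2‑dihydronaphthalen‑1‑yl]‑2,6‑dimethoxyphenol | COc1cc([C@H]2c3c(cc(OC)c(O)c3OC)C=C(C)[C@H]2C)cc(OC)c1O | target

## Step count and risks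
Total step count: 6. Longest linear sequence: 6.

**Most likely to fail: step 3.** The isobenzofuran may form too slowly, or may be hydrated or oxidised before the cycloaddition. The ee may also drop with the unsymmetrical furan.

The fallback separates furan formation from the cycloaddition and moves the chirality to a Lewis acid. It sets out from 4 and returns at 9.
- PPTS in MeOH gives the cyclic methyl acetal 1,4,6‑trimethoxy‑5‑(methoxymethoxy)‑3‑aryl‑1,3‑dihydro‑2‑benzofuran F1.
- LDA‑induced 1,4‑elimination of methanol gives a cold solution of 6.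
- This solution is added at −78 °C to 3‑[(E)‑but‑2‑enoyl]‑1,3‑oxazolidin‑2‑one bound to a chiral Cu(II)–bis(oxazoline) complex, using the ligand enantiomer that gives the sense of 7. The product is the imide cycloadduct F2.
- LiBH4 gives the primary alcohol F3, and MsCl/Et3N gives the mesylate F4.
- LiEt3BH displaces the mesylate to give 9.

**Second: step 5.** The risks are loss of a proton from the C1 cation (which would scramble C2), over‑reduction at C4, and insufficient facial selectivity.

The fallback replaces the cation/silane pair with a neutral quinone methide and borohydride. It sets out from 9 and returns at 11.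
- TMSBr at −40 °C followed by aqueous work‑up strips both MOM groups to give the bridged bis‑phenol F5.
- In Et3N/MeOH this opens reversibly to the p‑quinone methide alcohol F6.
- The quinone methide is removed as it forms by NaBH4 at −78 °C. This is a 1,6‑hydride addition anti to the C2 methyl, and it gives the phenolic 4‑hydroxy‑tetralin F7.
- PPTS in warm THF then dehydrates F7 to 11.

**Third: step 2.** The risks are sluggish or unselective lithiation and butyl addition to the electrophile.

The fallback uses halogen–metal exchange in place of C–H lithiation. It sets out from 2 and returns at 4.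
- NBS gives 2‑bromo‑3,5‑dimethoxy‑4‑(methoxymethoxy)benzaldehyde F8.
- Ethylene glycol with PPTS gives the dioxolane F9.
- n‑BuLi at −78 °C followed by 2 gives the hydroxy dioxolane F10.
- Brief treatment with aqueous oxalic acid releases 4.

Further compounds
F1 | step 3 | 1,4,6‑trimethoxy‑5‑(methoxymethoxy)‑3‑[3,5‑dimethoxy‑4‑(methoxymethoxy)phenyl]‑1,3‑dihydro‑2‑benzofuran (diastereomer mixture) | COC1OC(c2cc(OC)c(OCOC)c(OC)c2)c2c(OC)c(OCOC)c(OC)cc12
F2 | step 3 | 3‑{[(1S,2R,3R,4S)‑1‑aryl‑6,8‑dimethoxy‑7‑(methoxymethoxy)‑3‑methyl‑1,2,3,4‑tetrahydro‑1,4‑epoxynaphthalen‑2‑yl]carbonyl}‑1,3‑oxazolidin‑2‑one | O=C(N1CCOC1=O)[C@@H]1[C@@H](C)[C@@H]2O[C@@]1(c3cc(OC)c(OCOC)c(OC)c3)c4c(OC)c(OCOC)c(OC)cc24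
F3 | step 3 | [(1S,2S,3R,4S)‑1‑aryl‑6,8‑dimethoxy‑7‑(methoxymethoxy)‑3‑methyl‑1,2,3,4‑tetrahydro‑1,4‑epoxynaphthalen‑2‑yl]methanol | OC[C@@H]1[C@@H](C)[C@@H]2O[C@@]1(c3cc(OC)c(OCOC)c(OC)c3)c4c(OC)c(OCOC)c(OC)cc24
F4 | step 3 | methanesulfonate of F3 | CS(=O)(=O)OC[C@@H]1[C@@H](C)[C@@H]2O[C@@]1(c3cc(OC)c(OCOC)c(OC)c3)c4c(OC)c(OCOC)c(OC)cc24
F5 | step 5 | (1S,2R,3R,4S)‑1‑(4‑hydroxy‑3,5‑dimethoxyphenyl)‑6,8‑dimethoxy‑2,3‑dimethyl‑1,2,3,4‑tetrahydro‑1,4‑epoxynaphthalen‑7‑ol | C[C@@H]1[C@@H](C)[C@@H]2O[C@@]1(c3cc(OC)c(O)c(OC)c3)c4c(OC)c(O)c(OC)cc24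
F6 | step 5 | p‑quinone methide alcohol (target numbering 2R,3R,4S; C1 exocyclic to the dienone) | COC1=CC(=C2c3c(OC)c(O)c(OC)cc3[C@@H](O)[C@H](C)[C@H]2C)C=C(OC)C1=O
F7 | step 5 | phenolic 4‑hydroxy‑tetralin (target numbering 1S,2S,3R,4S) | COc1cc([C@H]2c3c(OC)c(O)c(OC)cc3[C@@H](O)[C@H](C)[C@H]2C)cc(OC)c1O
F8 | step 2 | 2‑bromo‑3,5‑dimethoxy‑4‑(methoxymethoxy)benzaldehyde | O=Cc1cc(OC)c(OCOC)c(OC)c1Br
F9 | step 2 | 2‑[2‑bromo‑3,5‑dimethoxy‑4‑(methoxymethoxy)phenyl]‑1,3‑dioxolane | Brc1c(OC)c(OCOC)c(OC)cc1C1OCCO1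
F10 | step 2 | [2‑(1,3‑dioxolan‑2‑yl)‑4,6‑dimethoxy‑5‑(methoxymethoxy)phenyl][3,5‑dimethoxy‑4‑(methoxymethoxy)phenyl]methanol (racemic) | OC(c1cc(OC)c(OCOC)c(OC)c1)c1c(OC)c(OCOC)c(OC)cc1C1OCCO1
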